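**Strategy**

Everything rests on disconnecting C3–C4 of ring A and reading what remains, ring B plus the C4 gem-dimethyl carbon, as a pinane: in (1S,5S)-verbenone C4 is already bonded to C5 and, through a sacrificial cyclobutane bond, to C7. That bridge steers a conjugate addition (C10) and an enolate alkylation (C9) to one face. In the key step a silyl Lewis acid breaks the C4–C7 bond; the released CMe2 cation is trapped by a pendant silyl enol ether, closing ring A as the trans-fused 2-ketone and unmasking ring B in one operation. The precursor is a bicyclo[3.1.1]heptan-2-one carrying the C9 side chain and a 2-silyloxyallyl arm on C10.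

Key step: step 7

Remark (assumption): labdane numbering is used throughout, also for the bicyclic precursors (labdane C4, C5, C6, C7, C8, C9, C10 = C6, C5, C7, C1, C2, C3, C4 of the bicyclo[3.1.1]heptane); (1S,5S)-verbenone and methyl hydrogen (R)-3-methylglutarate are taken as enantiopure commercial materials (verbenone of lower ee would be upgraded or made from (−)-α-pinene of high ee).

**Route**

Step 1
Reactants: 1 methyl hydrogen (R)-3-methylglutarate [(3R)-5-methoxy-3-methyl-5-oxopentanoic acid]
Product: 3 (S)-4-methyltetrahydro-2H-pyran-2-one, via hydroxy acid 2 (not isolated)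
Conditions: LiBH4 (2.2 equiv), THF, 0 °C to rt; 2 M HCl; then cat. TsOH, PhMe, 60 °C
Reagents that add atoms: none
Why: Chemoselective LiBH4 reduction of the ester in the presence of the lithium carboxylate followed by acid-catalysed lactonisation should give the δ-lactone, the stereocentre (future C13) being untouched while the choice of the reduced terminus fixes its sense.

Step 2
Reactants: 3 (S)-4-methyltetrahydro-2H-pyran-2-one
Product: 5 methyl (R)-5-iodo-3-methylpentanoate, via silyl ester 4 (not isolated)
Conditions: TMSI (1.2 equiv), CH2Cl2, rt; then MeOH (excess), rt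
Reagents that add atoms: iodotrimethylsilane, C[Si](C)(C)I; methanol, CO
Why: Silyl iodide cleavage of the lactone (O-silylation, then SN2 attack of iodide at the primary O–CH2) followed by methanolysis of the silyl ester and HI-catalysed Fischer esterification should give the iodo ester without touching the stereocentre.

Step 3
Reactants: 6 (1S,5S)-(−)-verbenone
Product: 8 (1S,4S,5S)-4,6,6-trimethyl-4-(2-methylallyl)bicyclo[3.1.1]heptan-2-one (methallyl anti to the CMe2 bridge), via C8 silyl enol ether 7 (not isolated)
Conditions: 2-methylallylMgCl (1.5 equiv), CuBr·SMe2 (1.5 equiv), LiCl, TMSCl (3 equiv), THF, −78 °C; then 1 M HCl, THF, 0 °C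
Reagents that add atoms: 2-methylallylmagnesium chloride, CC(=C)C[Mg]Cl; chlorotrimethylsilane, C[Si](C)(C)Cl (silicon in 7 only)
Why: TMSCl-assisted conjugate addition of the allylic copper reagent to the β,β-disubstituted enone should occur on the face of C10 opposite the CMe2 bridge (its syn methyl covers the other face), so that the new quaternary C10 carries the methallyl arm trans and the methyl cis to C4 across C5–C10, the relationship of a trans-decalin; mild acid then hydrolyses the enol silane.

Step 4
Reactants: 8 (1S,4S,5S)-4,6,6-trimethyl-4-(2-methylallyl)bicyclo[3.1.1]heptan-2-one; 5 methyl (R)-5-iodo-3-methylpentanoate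
Product: 10 methyl (3S)-3-methyl-5-[4,6,6-trimethyl-4-(2-methylallyl)-2-oxobicyclo[3.1.1]hept-3-yl]pentanoate (side chain anti to the CMe2 bridge), via lithium enolate 9 (not isolated)
Conditions: LDA (1.1 equiv), THF, −78 °C; then 5 (1.3 equiv), HMPA (3 equiv), −78 to −10 °C
Reagents that add atoms: none
Why: Enolate alkylation: C9 is the only enolisable position (C7 is a bridgehead) and the primary iodide should be attacked by the enolate face opposite the CMe2 bridge, which sets C9 with the side chain cis to the methallyl arm and trans to the C10 methyl as in the target.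

Step 5
Reactants: 10 methyl (3S)-3-methyl-5-[4,6,6-trimethyl-4-(2-methylallyl)-2-oxobicyclo[3.1.1]hept-3-yl]pentanoate
Product: 12 methyl (3S)-3-methyl-5-[4,6,6-trimethyl-2-oxo-4-(2-oxopropyl)bicyclo[3.1.1]hept-3-yl]pentanoate, via ozonide 11 (not isolated)
Conditions: O3, CH2Cl2, −78 °C; then PPh3, −78 °C to rt
Reagents that add atoms: ozone, [O-][O+]=O
Why: Ozonolysis with reductive work-up cleaves the only C=C bond (the 1,1-disubstituted methallyl alkene) to the methyl ketone, leaving ketone, ester and all stereocentres alone.

Step 6
Reactants: 12 methyl (3S)-3-methyl-5-[4,6,6-trimethyl-2-oxo-4-(2-oxopropyl)bicyclo[3.1.1]hept-3-yl]pentanoate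
Product: 13 methyl (3S)-3-methyl-5-{4,6,6-trimethyl-2-oxo-4-[2-(trimethylsilyloxy)allyl]bicyclo[3.1.1]hept-3-yl}pentanoate
Conditions: LDA (1.05 equiv), TMSCl (3 equiv, present from the start), THF, −78 °C; pentane, filtration, no aqueous work-up
Reagents that add atoms: chlorotrimethylsilane, C[Si](C)(C)Cl
Why: Kinetic enolisation with in situ O-silylation should occur at the unhindered CH3 of the methyl ketone (the ring ketone offers only a bridgehead H and the buried tertiary C9–H, the ester is less acidic), the internal TMSCl quench forestalling intramolecular aldol addition to C8.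

Step 7
Reactants: 13 methyl (3S)-3-methyl-5-{4,6,6-trimethyl-2-oxo-4-[2-(trimethylsilyloxy)allyl]bicyclo[3.1.1]hept-3-yl}pentanoate
Product: 14 methyl (5R,9R,10R,13S)-2-oxo-8-(trimethylsilyloxy)-17-norlabd-7-en-15-oate (trans-decalin)
Conditions: TMSOTf (20 mol%), 2,6-di-tert-butyl-4-methylpyridine (10 mol%), CH2Cl2, −78 to 0 °C; Et3N quench, pentane filtration, crude 14 used directly
Reagents that add atoms: none
Why: Proposed new method: Me3Si+ from TMSOTf activates the C8 carbonyl of the pinan-2-one, the strained C4–C7 cyclobutane bond ionises (push from the forming C8 silyl enol ether, pull of the tertiary CMe2 cation, release of ring strain), C3 of the pendant silyl enol ether captures the C4 cation, and the resulting C2 silyloxocarbenium ion hands its silyl group to the next C8 carbonyl, so the isomerisation should be catalytic. The closest known reaction types are the Lewis-acid opening of pinan-2-ones in which a tethered phenol oxygen captures the CMe2 cation to form a gem-dimethyl pyran, and the Reetz α-tert-alkylation of silyl enol ethers by tertiary cations; here the two are merged with a carbon π-nucleophile. Ring A closes in a 6-endo-trig mode with respect to the enol ether, through a chair transition state in which C5–C4 and C10–C1 are both equatorial on ring B, which gives the trans-decalin. No new stereocentre is formed (C4 is CMe2, C2 a carbonyl); C5, C9 and C10 pass through unchanged, and the trans ring fusion follows from the anti-to-bridge addition of step 3. The step needs carbon capture of the cation to beat proton loss, 1,2-hydride shift from C5 and aldol-type addition of the enol ether to C8: the six-membered chair places C3 over the cation, the hindered base removes adventitious TfOH, and C8 is flanked by a bridgehead and the branched C9. Because a silyl group and not a proton is transferred, C8 emerges as its Δ7 silyl enol ether, so C9 cannot epimerise and the two carbonyls are differentiated.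

Step 8
Reactants: 14 methyl (5R,9R,10R,13S)-2-oxo-8-(trimethylsilyloxy)-17-norlabd-7-en-15-oate
Product: 16 methyl (2S,5R,9R,10R,13S)-2-hydroxy-8-oxo-17-norlabdan-15-oate, via hydroxy silyl enol ether 15 (not isolated)
Conditions: L-Selectride (1.3 equiv), THF, −78 °C; then AcOH, THF/H2O, 0 °C
Reagents that add atoms: none
Why: Hydride delivery by the bulky borohydride to the C2 ketone should come from the equatorial side, the axial trajectory being blocked by the syn-axial C10 and C4 methyl groups, to give the axial 2-alcohol cis to the C10 methyl, while C8 is protected as its silyl enol ether and is released afterwards by kinetic C7-protonation without touching C9.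

Step 9
Reactants: 16 methyl (2S,5R,9R,10R,13S)-2-hydroxy-8-oxo-17-norlabdan-15-oate
Product: 17 methyl (2S,5R,9S,10R,13S)-2-hydroxylabd-8(17)-en-15-oate
Conditions: Zn, CH2Br2, TiCl4 (Lombardo reagent, excess), THF/CH2Cl2, 0 °C to rt
Reagents that add atoms: dibromomethane, BrCBr
Why: Lombardo methylenation: the non-basic gem-dizinc/titanium reagent should convert the hindered, enolisable C8 ketone into the exocyclic methylene without epimerising the axial C9 centre and tolerates the ester and the free hydroxyl.

Step 10
Reactants: 17 methyl (2S,5R,9S,10R,13S)-2-hydroxylabd-8(17)-en-15-oate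
Product: 18 methyl (2S,5R,9S,10R,13S)-2-(3-methylbutanoyloxy)labd-8(17)-en-15-oate
Conditions: 3-methylbutanoic anhydride (3 equiv), DMAP (0.5 equiv), Et3N, CH2Cl2, rt to 40 °C
Reagents that add atoms: 3-methylbutanoic anhydride, CC(C)CC(=O)OC(=O)CC(C)C
Why: DMAP-catalysed acylation (nucleophilic acyl-transfer catalysis) should esterify the hindered axial 2-hydroxyl with retention, there being no epimerisable centre left next to a carbonyl.

Step 11
Reactants: 18 methyl (2S,5R,9S,10R,13S)-2-(3-methylbutanoyloxy)labd-8(17)-en-15-oate
Product: 19 (2S,5R,9S,10R,13S)-2-(3-methylbutanoyloxy)labd-8(17)-en-15-oic acid (CNP0168901.1)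
Conditions: LiOH·H2O (3 equiv), THF/MeOH/H2O, 0 °C to rt; then dilute HCl to pH 3
Reagents that add atoms: lithium hydroxide, [Li+].[OH-]
Why: Saponification should cleave the unhindered primary methyl ester selectively, the secondary isovalerate being shielded by the two syn-axial methyl groups, and acidification then liberates the acid.

**Compound list**

1 | methyl hydrogen (R)-3-methylglutarate | COC(=O)C[C@H](C)CC(=O)O | starting material
2 | (S)-5-hydroxy-3-methylpentanoic acid | OCC[C@H](C)CC(=O)O | intermediate
3 | (S)-4-methyltetrahydro-2H-pyran-2-one | O=C1C[C@@H](C)CCO1 | intermediate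
4 | trimethylsilyl (R)-5-iodo-3-methylpentanoate | C[Si](C)(C)OC(=O)C[C@@H](C)CCI | intermediate
5 | methyl (R)-5-iodo-3-methylpentanoate | COC(=O)C[C@@H](C)CCI | intermediate
6 | (1S,5S)-(−)-verbenone | CC1=CC(=O)[C@H]2C[C@@H]1C2(C)C | starting material
7 | trimethylsilyl enol ether of 8 | C[Si](C)(C)OC1=C[C@](C)(CC(C)=C)[C@@H]2C[C@H]1C2(C)C | intermediate
8 | (1S,4S,5S)-4,6,6-trimethyl-4-(2-methylallyl)bicyclo[3.1.1]heptan-2-one | O=C1C[C@](C)(CC(C)=C)[C@@H]2C[C@H]1C2(C)C | intermediate
9 | lithium enolate of 8 | [Li]OC1=C[C@](C)(CC(C)=C)[C@@H]2C[C@H]1C2(C)C | intermediate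
10 | methyl (3S)-3-methyl-5-[4,6,6-trimethyl-4-(2-methylallyl)-2-oxobicyclo[3.1.1]hept-3-yl]pentanoate | O=C1[C@H](CC[C@H](C)CC(=O)OC)[C@](C)(CC(C)=C)[C@@H]2C[C@H]1C2(C)C | intermediate
11 | secondary ozonide of 10 | O=C1[C@H](CC[C@H](C)CC(=O)OC)[C@](C)(CC3(C)OOCO3)[C@@H]2C[C@H]1C2(C)C | intermediate
12 | methyl (3S)-3-methyl-5-[4,6,6-trimethyl-2-oxo-4-(2-oxopropyl)bicyclo[3.1.1]hept-3-yl]pentanoate | O=C1[C@H](CC[C@H](C)CC(=O)OC)[C@](C)(CC(C)=O)[C@@H]2C[C@H]1C2(C)C | intermediate
13 | methyl (3S)-3-methyl-5-{4,6,6-trimethyl-2-oxo-4-[2-(trimethylsilyloxy)allyl]bicyclo[3.1.1]hept-3-yl}pentanoate | O=C1[C@H](CC[C@H](C)CC(=O)OC)[C@](C)(CC(=C)O[Si](C)(C)C)[C@@H]2C[C@H]1C2(C)C | intermediate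
14 | methyl (5R,9R,10R,13S)-2-oxo-8-(trimethylsilyloxy)-17-norlabd-7-en-15-oate | C[Si](C)(C)OC1=CC[C@@H]2C(C)(C)CC(=O)C[C@@]2(C)[C@H]1CC[C@H](C)CC(=O)OC | intermediate
15 | methyl (2S,5R,9R,10R,13S)-2-hydroxy-8-(trimethylsilyloxy)-17-norlabd-7-en-15-oate | C[Si](C)(C)OC1=CC[C@@H]2C(C)(C)C[C@H](O)C[C@@]2(C)[C@H]1CC[C@H](C)CC(=O)OC | intermediate
16 | methyl (2S,5R,9R,10R,13S)-2-hydroxy-8-oxo-17-norlabdan-15-oate | O=C1CC[C@@H]2C(C)(C)C[C@H](O)C[C@@]2(C)[C@H]1CC[C@H](C)CC(=O)OC | intermediate
17 | methyl (2S,5R,9S,10R,13S)-2-hydroxylabd-8(17)-en-15-oate | C=C1CC[C@@H]2C(C)(C)C[C@H](O)C[C@@]2(C)[C@H]1CC[C@H](C)CC(=O)OC | intermediate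
18 | methyl (2S,5R,9S,10R,13S)-2-(3-methylbutanoyloxy)labd-8(17)-en-15-oate | C=C1CC[C@@H]2C(C)(C)C[C@H](OC(=O)CC(C)C)C[C@@]2(C)[C@H]1CC[C@H](C)CC(=O)OC | intermediate
19 | (2S,5R,9S,10R,13S)-2-(3-methylbutanoyloxy)labd-8(17)-en-15-oic acid | C=C1CC[C@@H]2C(C)(C)C[C@H](OC(=O)CC(C)C)C[C@@]2(C)[C@H]1CC[C@H](C)CC(=O)O | target

**Step count and risks**

Total steps: 11. Longest linear sequence: 10 (from 1 through steps 1, 2 and 4–11); 9 from verbenone 6.

Steps most likely to fail:

Step 7. Carbon capture of the C4 cation may lose out to proton loss or a 1,2-hydride shift from C5, or the silyl enol ether may add aldol-fashion to the activated C8 carbonyl before the cyclobutane ionises. The fallback separates ionisation and C–C bond formation into two known reactions. From 13, iodotrimethylsilane (1.05 equiv, CH2Cl2, −40 °C; the known silyl iodide opening of cyclobutyl ketones) should give the ring-opened tertiary iodide bis(silyl enol ether) F1. An intramolecular Reetz α-tert-alkylation of its 2-silyloxyallyl group by the tertiary iodide (cat. ZnI2, CH2Cl2, −40 to 0 °C) should then close ring A and return to the route at 14.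

Step 3. The allylic organometallic may add 1,2 to the carbonyl, or the allylic copper species may decompose, faster than it attacks the hindered β-carbon. The fallback makes the 1,2-addition deliberate. From 6, 2-methylallylmagnesium chloride (THF, −78 °C; attack anti to the CMe2 bridge) should give the tertiary dienol F2. Its potassium alkoxide (KH, 18-crown-6, THF, 0 °C to rt) should undergo anionic oxy-Cope rearrangement, which carries the methallyl group suprafacially to C10 on the same face. Protonation of the resulting enolate returns to the route at 8.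

Step 4. SN2 attack of the hindered enolate on the unactivated iodide may be slow enough for proton transfer, loss of HI from the iodide or attack on the ester carbonyl to take over. The fallback uses an azaenolate. From 8, the N,N-dimethylhydrazone F3 is formed (Me2NNH2, cat. TsOH, EtOH, reflux). Its lithium azaenolate (LDA, THF, −78 °C), a much stronger SN2 nucleophile, is alkylated with 5, again anti to the bridge, to give the alkylated hydrazone F4. Mild hydrolysis (aq. oxalic acid, Et2O) returns to the route at 10.

Further compounds
F1 | step 7 | methyl (3S)-5-{5-(2-iodopropan-2-yl)-6-methyl-2-(trimethylsilyloxy)-6-[2-(trimethylsilyloxy)allyl]cyclohex-2-en-1-yl}-3-methylpentanoate | C[Si](C)(C)OC1=CC[C@H](C(C)(C)I)[C@@](C)(CC(=C)O[Si](C)(C)C)[C@H]1CC[C@H](C)CC(=O)OC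
F2 | step 3 | 4,6,6-trimethyl-2-(2-methylallyl)bicyclo[3.1.1]hept-3-en-2-ol (methallyl anti to the CMe2 bridge) | CC1=C[C@@](O)(CC(C)=C)[C@H]2C[C@@H]1C2(C)C
F3 | step 4 | N,N-dimethylhydrazone of 8 | CN(C)N=C1C[C@](C)(CC(C)=C)[C@@H]2C[C@H]1C2(C)C
F4 | step 4 | N,N-dimethylhydrazone of 10 | CN(C)N=C1[C@H](CC[C@H](C)CC(=O)OC)[C@](C)(CC(C)=C)[C@@H]2C[C@H]1C2(C)C
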